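Late in the red run target falls, from 50% at 5.00 h to 39% at 12.0 h, with the solid substrate reading 0% at the start of that stretch. Read as first-order decay, this gives 28.2 h, the loss time: the time in which target falls by a factor e once the solid no longer feeds it.

| setting | red | flask |
|---|---|---|
| solid substrate | 0.59 M | 0.59 M |
| gas | 62 mM (held) | 62 mM (held) |
| remark | the very flask that is asked about, followed so far |  |
| time |  | 40 h |

- red (time / h: target / %, solid substrate / %): 0.833: 17, 72; 2.00: 38, 30; 5.00: 50, 0; 12.0: 39, 2

(each reading ± 2 percentage points)

- as a solid, counted per litre of solution: solid substrate
- at the start none of the solid substrate is in solution
- at the start none of the gas is in solution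

* the moment within 40 h at which there is most target
* the amount of target, in percent of the solid substrate charged, at that time

The second time is the feed time, the estimated moment at which the solid substrate is used up. The line through the solid readings 72% and 30% reaches zero at 2.83 h. In the red flask the loss time is ten times the feed time, so the peak should lie near the end of the feed, and the late decline is a small correction to it. Running that decline back from 5.00 h to the feed time gives, as this reckoning's own reading, 54.0%.

The forecast puts the peak later than the feed time and slightly lower than this reckoning: 3.5 h (2.8 h to 5 h) and 53% (50% to 57%), on the ground that “Once the solid is gone, formation stops soon after, apart from a small dissolved residue.”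

The red flask gives 56.4% at 3.30 h, inside both ranges.

    solid substrate ⇌ dissolved substrate, rate k1*(cs1 - [dissolved substrate]) while solid is left; crystals form when [dissolved substrate] > cs1 (solubility = 0.270 M, k = 0.0150 min⁻¹)
    gas ⇌ reagent, rate k2*(csat - [reagent]) (kL = 1.00 min⁻¹)
    dissolved substrate + reagent ⇌ target (K = 660 L mol⁻¹, k = 0.950 L mol⁻¹ min⁻¹)
    dissolved substrate + target → side product (k = 0.0700 L mol⁻¹ min⁻¹)

At the best time the red flask already holds 41.3% of side product; taking away the passing of dissolved substrate + target into side product lifts the highest target from 56.4% to 97.6%, the largest single effect. From that peak the loss time gives 50.2% at 6.60 h, and the red flask holds 48.9%. For the same flask left until 25 h it gives 26.1%, and that flask ends with 26.2%.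

The numbers in the tables are calculated for substances that don't exist; noise was put on by code.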